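# Podocarpusflavone A by a triyne-to-benzyne cascade: synthesis proposal

## Analysis of the target

Podocarpusflavone A (23) is a biflavone: two 5,7-dioxygenated flavones joined by a single biaryl bond from C3' of ring B of unit 1 (an apigenin unit) to C8'' of ring A of unit 2 (an acacetin unit, atoms double-primed, its methoxyphenyl ring triple-primed). The molecule has no stereocentre, and the C3'–C8'' axis, although flanked by O4', O7'' and C8a'', is treated as configurationally labile, so no stereochemical element has to be set. The sensitive groups are five phenols (two of them chelated to the C4 and C4'' carbonyls), two pyranones that open under hot strong base, and the one methyl ether at O4''', which must survive while five other oxygens are unmasked. The synthesis is hard because the inter-flavone bond ends on C8'', a carbon with two ortho substituents in a ring whose C6'' is electronically almost its twin. Coupling and substitution approaches therefore face both steric hindrance and a 6''/8'' ambiguity, and the two flavone units differ only by one O-methyl group. The strategy rests on the benzene ring of unit 2, in which every carbon has a defined role: C4a'' (acyl), C5'' (O), C6'' (H), C7'' (O), C8'' (ring B) and C8a'' (O1''). These six carbons map onto three alkynes: a 1,3-diyne C4a''≡C5''–C6''≡C7'' capped by O7'', and an alkyne C8a''≡C8'' that carries O1'' and ring B. The remaining pyranone atoms O1''–C2''=C3''–C4'' serve as the tether, and C5''≡C6'' is left as a benzyne that receives O5''.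

## Retrosynthetic reasoning

**23 ⇐ 22.** The last operation should only unmask oxygen. All five phenols of 23 are taken back to benzyl ethers in 22. Benzyl aryl ethers fall to a boron Lewis acid at low temperature, where the unchelated aryl methyl ether at O4''' is expected to stay. No skeletal bond is cut.

**22 ⇐ 21 ⇐ 18 + 20.** Unit 1 is an ordinary flavone and is taken apart in the ordinary way. The O1–C2 bond is cut to give the o-hydroxyaryl 1,3-diketone 21. The C2–C3 bond is then cut to give the methyl benzoate 18, which already contains unit 2 and ring B, and the acetophenone 20. Cutting here and not at the biaryl bond keeps the hindered C3'–C8'' bond out of the endgame. In the forward direction a crossed Claisen condensation must join the doubly deprotonated 20 to the ester of 18, and acid must then close the pyranone. Compound 20 is the twofold benzyl ether of the phloroglucinol ketone 19; its hydrogen-bonded hydroxyl stays free.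

**18 ⇐ 16 (via 17).** Compound 18 differs from the cycloaddition product 16 only in its oxygen substituents at C5'' and C7''. The acetate and silyl ether of 16 would not pass cleanly through enolate chemistry, so they are exchanged for benzyl ethers in one flask through the diol 17.

**16 ⇐ 15 ⇐ 14 (key disconnection).** The benzene ring and the pyranone of unit 2 are opened together. The C5''–O bond is cut to leave the benzyne 15, and the C4a''–C8a'' and C7''–C8'' bonds are then cut to give the acyclic triyne 14. Cutting here is preferred to cutting the biaryl bond because every substituent of unit 2 is placed by connectivity: ring B sits on the alkyne carbon that becomes C8'', O1'' is already bonded to C8a'', and O7'' caps the diyne. No 6''-aryl isomer can form and no hindered cross-coupling is needed. The forward reaction has to bring the (Z)-enone-tethered diyne and ynol ether together thermally and deliver an oxygen nucleophile to C5'' and not to C6''.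

**14 ⇐ 9 + 12 (via 13).** The C4''–C4a'' bond is cut between the carbonyl and the diyne. This splits 14 into the Weinreb amide 9, which carries the fragile alkynyl enol ether, and a four-carbon siloxydiynyl anion 13. The anion is reached from the siloxy enyne 12 by loss of methoxide, which avoids a separate C-deprotection next to a silyl ynol ether. An acyl substitution on a Weinreb amide stops at the ketone, and it is the mildest way to introduce the electrophilic diynone last.

**9 ⇐ 7 (via 8).** The ynol ether triple bond C8a''≡C8'' is taken back to a ketone: enol triflate 8, then α-alkoxy ketone 7. Direct alkynylation of the enol oxygen (for instance copper-mediated coupling with a 1,1-dihaloalkene) is not used. The enol of a 1,3-dicarbonyl compound reacts with such partners at carbon, so furans are the likely outcome, not an enol ynol ether. Elimination from an enol triflate makes the C(sp)–O unit from an ordinary ether instead.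

**7 ⇐ 6 ⇐ 2 + 5.** The O1''–C2'' bond is cut. Conjugate addition of the primary alcohol 5 to the alkynyl Weinreb amide 2 forms the enol ether 6, and trans addition across the alkyne gives the Z geometry that the key step needs. The ketone of ring B's side chain is carried as a dimethyl ketal in 5 and 6, because a free α-hydroxy ketone would follow the oxa-Michael addition with an aldol closure to a furan. Mild acid then releases 7.

**5 ⇐ 4 ⇐ 3; 2 ⇐ 1; 12 ⇐ 10 (via 11).** Compound 5 is the α-hydroxy dimethyl ketal of the benzyl-protected acetophenone 4, itself from the phenol 3. Compound 2 is the carbamoylation product of the arylalkyne 1. Compound 12 is made from the methoxy enyne 10 by oxidation of its acetylide to the ynolate 11 and O-silylation.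

## Alternatives that were turned down

**Alternative 1:** Here the C2–C3 and C2''–C3'' bonds are both disconnected, so that both pyranones are unravelled to aryl esters on one biaryl, the diester A2. In the forward direction strong base should trigger two intramolecular O-to-C acyl shifts (Baker–Venkataraman) to give the bis(1,3-diketone) A1, and acid should then close both pyranones. In its favour, every bond-forming event is standard flavone chemistry, the methoxyphenyl and hydroxyphenyl ends are distinguished simply by the choice of acyl partners, and the end of the route is short. Against it, the key step closes no ring and leaves the real problem untouched: the C3'–C8'' bond must already exist in A2, so a hindered cross-coupling onto a trioxygenated acetophenone ring is still required. In addition, the ester of unit 2 must sit on the phenol wedged between the acetyl group and the biaryl, and two different aryl esters under base can exchange acyl groups between molecules and scramble the two diketones. On reliability this alternative is clearly stronger than the chosen route, and its step count is no worse. What the chosen route offers in its place is that the biaryl bond is never made by coupling, the substitution pattern of unit 2 follows from connectivity, and two rings and three skeletal bonds arise in one operation.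

**Alternative 2:** Here ring A of unit 2 is disconnected into a four-carbon vinylketene, released from the cyclobutenone A4, and the two carbons of the aryl siloxyalkyne A5 that already bears ring B. In the forward direction heating the two should give, by electrocyclic opening, [2+2] addition, reopening and six-electron closure, the biaryl phenol A3, with ring B between a free hydroxyl and a siloxy group. In its favour, this benzannulation is well precedented for siloxyalkynes, its regiochemistry is dictated by the mechanism, ring B is attached without any cross-coupling, and the siloxyalkyne chemistry is shared with the chosen route. Against it for this target, only the benzene ring is formed. C4a'' arrives as C–H, so the C4'' acyl carbon and the whole pyranone must be added by a separate acylation and diketone sequence. O5'' arrives as an ethyl ether that must later be cleaved beside the O4''' methyl ether, and the bromide must still be turned into the carboxyl carbon of unit 1. The key step of this alternative is safer than step 9 of the chosen route. The chosen route offers instead a key step that delivers the complete chromone with its carbonyl and O5'' in place, which saves the linear steps that A3 would still need.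

**Alternative 3:** Here ring B is disconnected at C1'–C2' and C5'–C6', so that it is grown last on a finished unit 2. In the forward direction the aminosiloxydiene A7, carried on C8'', should add to methyl propiolate A8 and lose dimethylamine to give the aromatic ester A6. In its favour, unit 2 is made by routine flavone chemistry, the cycloaddition is a polarity-matched reaction of known type, no biaryl coupling is needed, and A6 is the silyl analogue of compound 18, so the endgame would be the same as here. Against it, the diene sits on a carbon with two ortho substituents, which crowds the approach of the dienophile to C2'. The amino diene is hydrolytically fragile, and its preparation needs several linear steps on an advanced flavone, including a regioselective condensation and an enol silylation beside the chromone carbonyl. This alternative is probably more reliable than the chosen route and of similar length. The chosen route offers in its place the assembly of unit 2 from acyclic pieces in one step, with no stage at which C6'' and C8'' of a preformed flavone must be told apart.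

Key step: step 9

Remark: the C3'–C8'' biaryl axis is treated as configurationally labile; no axial descriptor is assigned.
Remark: compound 10 is taken as the commercial technical-grade enyne, dried and distilled before use.

## Route

Step 1
Reactants: 1 1-ethynyl-4-methoxybenzene
Product: 2 N-methoxy-3-(4-methoxyphenyl)-N-methylprop-2-ynamide
Conditions: n-BuLi, THF, −78 °C; ClC(O)N(OMe)Me, −78 → 0 °C
Reagents that add atoms: N-methoxy-N-methylcarbamoyl chloride, CON(C)C(Cl)=O
Why: Acylation of a lithium acetylide with a carbamoyl chloride is a standard route to alkynyl Weinreb amides; the aryl methyl ether is inert.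

Step 2
Reactants: 3 methyl 3-acetyl-4-hydroxybenzoate
Product: 4 methyl 3-acetyl-4-(benzyloxy)benzoate
Conditions: BnBr, K2CO3, DMF, 60 °C
Reagents that add atoms: benzyl bromide, BrCc1ccccc1
Why: Williamson etherification of a phenol; warming overcomes the hydrogen bond to the ortho acetyl group, and the methyl ester is untouched by carbonate.

Step 3
Reactants: 4 methyl 3-acetyl-4-(benzyloxy)benzoate
Product: 5 methyl 4-(benzyloxy)-3-(2-hydroxy-1,1-dimethoxyethyl)benzoate
Conditions: PhI(OAc)2, KOH, MeOH, 0 °C → rt
Reagents that add atoms: methanol, CO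
Why: α-Hydroxylation of an aryl methyl ketone with a trivalent iodine reagent in basic methanol (Moriarty oxidation) gives the α-hydroxy dimethyl ketal through a methoxy epoxide; in methanol the methyl ester can only exchange with its own alkoxide, and the low temperature limits saponification.

Step 4
Reactants: 2 N-methoxy-3-(4-methoxyphenyl)-N-methylprop-2-ynamide; 5 methyl 4-(benzyloxy)-3-(2-hydroxy-1,1-dimethoxyethyl)benzoate
Product: 6 methyl 4-(benzyloxy)-3-(2-{[(1Z)-3-[methoxy(methyl)amino]-1-(4-methoxyphenyl)-3-oxoprop-1-en-1-yl]oxy}-1,1-dimethoxyethyl)benzoate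
Conditions: NaH (0.2 equiv), THF, 0 °C → rt
Reagents that add atoms: none
Why: Alkoxide-catalysed oxa-Michael addition of a primary alcohol to an alkynyl amide; trans addition of O–H across the triple bond places the ether oxygen cis to the amide carbonyl (Z), as in the classical formation of β-aryloxycinnamates from arylpropiolates. The ketal removes the enolisable ketone that would otherwise close to a furan, and the alkoxide of 5 is the only alkoxide present.

Step 5
Reactants: 6 methyl 4-(benzyloxy)-3-(2-{[(1Z)-3-[methoxy(methyl)amino]-1-(4-methoxyphenyl)-3-oxoprop-1-en-1-yl]oxy}-1,1-dimethoxyethyl)benzoate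
Product: 7 methyl 4-(benzyloxy)-3-({[(1Z)-3-[methoxy(methyl)amino]-1-(4-methoxyphenyl)-3-oxoprop-1-en-1-yl]oxy}acetyl)benzoate
Conditions: TsOH·H2O (cat.), acetone–H2O, rt
Reagents that add atoms: water, O
Why: Acid hydrolysis of an aryl dimethyl ketal, which should be far faster than protonation of the carbonyl-conjugated enol ether; the benzyl ether, ester and Weinreb amide are stable to dilute acid at room temperature.

Step 6
Reactants: 7 methyl 4-(benzyloxy)-3-({[(1Z)-3-[methoxy(methyl)amino]-1-(4-methoxyphenyl)-3-oxoprop-1-en-1-yl]oxy}acetyl)benzoate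
Product: 9 methyl 4-(benzyloxy)-3-({[(1Z)-3-[methoxy(methyl)amino]-1-(4-methoxyphenyl)-3-oxoprop-1-en-1-yl]oxy}ethynyl)benzoate, via enol triflate 8 (not isolated)
Conditions: LiN(SiMe3)2, PhNTf2, THF, −78 → 0 °C; then KOtBu, −78 → −20 °C
Reagents that add atoms: none
Why: Enol triflate formation from an α-alkoxy aryl ketone and base-induced anti elimination of triflate is the established enol-sulfonate route to ynol ethers; lithium chelation between the enolate and ether oxygens should give the Z enol triflate, whose vinylic hydrogen is anti to the leaving group. The amide base is non-nucleophilic, and the ester and Weinreb amide should tolerate the brief low-temperature exposure to KOtBu.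

Step 7
Reactants: 10 (Z)-1-methoxybut-1-en-3-yne
Product: 12 {[(3Z)-4-methoxybut-3-en-1-yn-1-yl]oxy}tri(propan-2-yl)silane, via lithium ynolate 11 (not isolated)
Conditions: LiN(SiMe3)2, THF, −78 °C; LiOOtBu (from t-BuOOH and LiN(SiMe3)2), −78 → 0 °C; TIPSOTf, −78 °C
Reagents that add atoms: tert-butyl hydroperoxide, CC(C)(C)OO; triisopropylsilyl trifluoromethanesulfonate, CC(C)[Si](C(C)C)(C(C)C)OS(=O)(=O)C(F)(F)F
Why: Oxidation of a lithium acetylide by lithium tert-butyl peroxide to the ynolate, followed by O-silylation with a bulky silyl triflate, is the standard preparation of triisopropylsiloxyalkynes from terminal alkynes; the enol ether is inert to these reagents and keeps its Z geometry.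

Step 8
Reactants: 12 {[(3Z)-4-methoxybut-3-en-1-yn-1-yl]oxy}tri(propan-2-yl)silane; 9 methyl 4-(benzyloxy)-3-({[(1Z)-3-[methoxy(methyl)amino]-1-(4-methoxyphenyl)-3-oxoprop-1-en-1-yl]oxy}ethynyl)benzoate
Product: 14 methyl 4-(benzyloxy)-3-({[(1Z)-1-(4-methoxyphenyl)-3-oxo-7-(triisopropylsiloxy)hept-1-ene-4,6-diyn-1-yl]oxy}ethynyl)benzoate, via lithium siloxybutadiynide 13 (not isolated)
Conditions: 12, LiN(iPr)2 (2.2 equiv), THF, −78 → −40 °C; then 9, −78 °C; aq. NH4Cl
Reagents that add atoms: none
Why: Base-induced anti elimination of methoxide from a (Z)-methoxy enyne, the known entry to butadiynyl anions, followed by deprotonation of the new terminal alkyne gives 13 without any C-deprotection beside the silyl ynol ether. Acyl substitution on the Weinreb amide then stops at the ketone through the stable chelate, and at −78 °C the 4-alkoxybenzoate is expected to be left alone.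

Step 9
Reactants: 14 methyl 4-(benzyloxy)-3-({[(1Z)-1-(4-methoxyphenyl)-3-oxo-7-(triisopropylsiloxy)hept-1-ene-4,6-diyn-1-yl]oxy}ethynyl)benzoate
Product: 16 methyl 3-[5-acetoxy-2-(4-methoxyphenyl)-4-oxo-7-(triisopropylsiloxy)-4H-chromen-8-yl]-4-(benzyloxy)benzoate, via benzyne 15 (not isolated)
Conditions: AcOH (3 equiv), PhCl (0.01 M), 100 °C, Ar, dark
Reagents that add atoms: acetic acid, CC(=O)O
Why: Proposed new method: on heating, the ketone-conjugated 1,3-diyne (C4a''≡C5''–C6''≡C7'') and the ynol ether alkyne (C8a''≡C8''), held in a 1,6 relationship by the (Z)-enone, should undergo an intramolecular hexadehydro-Diels–Alder reaction, probably stepwise through a diradical formed by C4a''–C8a'' bonding, to give benzyne 15. The closest known reaction type is the thermal cycloisomerisation of tethered triynes to benzynes with capture by a carboxylic acid; new here are the four-atom enone tether that ends in an ynol ether oxygen and the siloxy-capped diyne. The pyranone closes as the six-membered tether ring when C4a'' bonds to C8a'', and the benzene ring closes as the [4+2] ring when C7'' bonds to C8''. Acetic acid then adds across C5''≡C6'' to form C5''–O and C6''–H, and no stereocentre is formed. Two selectivities are needed: the alkene must be Z, which steps 4 to 8 carry through and which acid-mediated equilibration of the push–pull enol ether can correct, and oxygen must go to C5''. The siloxy group at C7'' should secure the second by making the aryne carbon remote from it the electrophilic one, helped by hydrogen bonding of the acid to the C4'' carbonyl and by the bulk of the silyl group beside C6''. The acid is kept to a few equivalents at high dilution so that capture of the benzyne, which is fast, outruns acid addition across the two ynol ethers of 14.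

Step 10
Reactants: 16 methyl 3-[5-acetoxy-2-(4-methoxyphenyl)-4-oxo-7-(triisopropylsiloxy)-4H-chromen-8-yl]-4-(benzyloxy)benzoate
Product: 18 methyl 4-(benzyloxy)-3-[5,7-bis(benzyloxy)-2-(4-methoxyphenyl)-4-oxo-4H-chromen-8-yl]benzoate, via dihydroxyflavone ester 17 (not isolated)
Conditions: K2CO3, MeOH–THF, rt; evaporate; BnBr, K2CO3, DMF, 60 °C
Reagents that add atoms: benzyl bromide, BrCc1ccccc1
Why: Methanolysis removes the aryl acetate and the 7-siloxy group, which behaves as a vinylogous silyl ester of the chromone and is labile to methoxide; Williamson benzylation then caps both phenols, with warming for the chelated 5-hydroxyl. The methyl ester is unchanged in methanol, and any earlier partial loss of acetyl or silyl from 16 is harmless because this step removes both.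

Step 11
Reactants: 19 2',4',6'-trihydroxyacetophenone
Product: 20 1-[2,4-bis(benzyloxy)-6-hydroxyphenyl]ethan-1-one
Conditions: BnBr (2.1 equiv), K2CO3, DMF, rt
Reagents that add atoms: benzyl bromide, BrCc1ccccc1
Why: Selective twofold Williamson etherification; the hydroxyl hydrogen-bonded to the acetyl group is the least nucleophilic and remains free.

Step 12
Reactants: 18 methyl 4-(benzyloxy)-3-[5,7-bis(benzyloxy)-2-(4-methoxyphenyl)-4-oxo-4H-chromen-8-yl]benzoate; 20 1-[2,4-bis(benzyloxy)-6-hydroxyphenyl]ethan-1-one
Product: 21 1-[2,4-bis(benzyloxy)-6-hydroxyphenyl]-3-{4-(benzyloxy)-3-[5,7-bis(benzyloxy)-2-(4-methoxyphenyl)-4-oxo-4H-chromen-8-yl]phenyl}propane-1,3-dione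
Conditions: 20 (1.5 equiv), LiN(SiMe3)2 (5 equiv), THF, −78 °C → rt
Reagents that add atoms: none
Why: Crossed Claisen condensation of the doubly deprotonated o-hydroxyacetophenone with a methyl benzoate, driven by deprotonation of the 1,3-diketone; the fully etherified 2-arylchromone of unit 2 has no acidic site and is a poor acceptor for the enolate at or below room temperature.

Step 13
Reactants: 21 1-[2,4-bis(benzyloxy)-6-hydroxyphenyl]-3-{4-(benzyloxy)-3-[5,7-bis(benzyloxy)-2-(4-methoxyphenyl)-4-oxo-4H-chromen-8-yl]phenyl}propane-1,3-dione
Product: 22 5,7-bis(benzyloxy)-8-{2-(benzyloxy)-5-[5,7-bis(benzyloxy)-4-oxo-4H-chromen-2-yl]phenyl}-2-(4-methoxyphenyl)-4H-chromen-4-one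
Conditions: TsOH·H2O (cat.), toluene, 100 °C
Reagents that add atoms: none
Why: Acid-catalysed cyclodehydration of an o-hydroxyaryl 1,3-diketone: the phenol adds to the carbonyl next to ring B and water is lost, which closes the pyranone of unit 1. Benzyl ethers tolerate catalytic sulfonic acid in toluene.

Step 14
Reactants: 22 5,7-bis(benzyloxy)-8-{2-(benzyloxy)-5-[5,7-bis(benzyloxy)-4-oxo-4H-chromen-2-yl]phenyl}-2-(4-methoxyphenyl)-4H-chromen-4-one
Product: 23 podocarpusflavone A
Conditions: BCl3, pentamethylbenzene, CH2Cl2, −78 → −30 °C; MeOH, aq. work-up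
Reagents that add atoms: none
Why: Lewis-acid debenzylation of aryl benzyl ethers with a cation scavenger; the unchelated aryl methyl ether at O4''' should survive BCl3 at low temperature, and the pyranones are stable to these conditions.

## Compound list

1 | 1-ethynyl-4-methoxybenzene | COc1ccc(C#C)cc1 | starting material
2 | N-methoxy-3-(4-methoxyphenyl)-N-methylprop-2-ynamide | COc1ccc(C#CC(=O)N(C)OC)cc1 | intermediate
3 | methyl 3-acetyl-4-hydroxybenzoate | CC(=O)c1cc(C(=O)OC)ccc1O | starting material
4 | methyl 3-acetyl-4-(benzyloxy)benzoate | CC(=O)c1cc(C(=O)OC)ccc1OCc1ccccc1 | intermediate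
5 | methyl 4-(benzyloxy)-3-(2-hydroxy-1,1-dimethoxyethyl)benzoate | COC(=O)c1ccc(OCc2ccccc2)c(C(OC)(OC)CO)c1 | intermediate
6 | methyl 4-(benzyloxy)-3-(2-{[(1Z)-3-[methoxy(methyl)amino]-1-(4-methoxyphenyl)-3-oxoprop-1-en-1-yl]oxy}-1,1-dimethoxyethyl)benzoate | COc1ccc(cc1)/C(OCC(OC)(OC)c1cc(C(=O)OC)ccc1OCc1ccccc1)=C/C(=O)N(C)OC | intermediate
7 | methyl 4-(benzyloxy)-3-({[(1Z)-3-[methoxy(methyl)amino]-1-(4-methoxyphenyl)-3-oxoprop-1-en-1-yl]oxy}acetyl)benzoate | COc1ccc(cc1)/C(OCC(=O)c1cc(C(=O)OC)ccc1OCc1ccccc1)=C/C(=O)N(C)OC | intermediate
8 | methyl 4-(benzyloxy)-3-[(Z)-2-{[(1Z)-3-[methoxy(methyl)amino]-1-(4-methoxyphenyl)-3-oxoprop-1-en-1-yl]oxy}-1-(trifluoromethanesulfonyloxy)ethenyl]benzoate (enol triflate, not isolated) | COc1ccc(cc1)/C(O/C=C(\OS(=O)(=O)C(F)(F)F)c1cc(C(=O)OC)ccc1OCc1ccccc1)=C/C(=O)N(C)OC | intermediate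
9 | methyl 4-(benzyloxy)-3-({[(1Z)-3-[methoxy(methyl)amino]-1-(4-methoxyphenyl)-3-oxoprop-1-en-1-yl]oxy}ethynyl)benzoate | COc1ccc(cc1)/C(OC#Cc1cc(C(=O)OC)ccc1OCc1ccccc1)=C/C(=O)N(C)OC | intermediate
10 | (Z)-1-methoxybut-1-en-3-yne | CO/C=C\C#C | starting material
11 | lithium (3Z)-4-methoxybut-3-en-1-yn-1-olate (not isolated) | CO/C=C\C#C[O-].[Li+] | intermediate
12 | {[(3Z)-4-methoxybut-3-en-1-yn-1-yl]oxy}tri(propan-2-yl)silane | CO/C=C\C#CO[Si](C(C)C)(C(C)C)C(C)C | intermediate
13 | lithium 4-(triisopropylsiloxy)buta-1,3-diyn-1-ide (not isolated) | [Li+].[C-]#CC#CO[Si](C(C)C)(C(C)C)C(C)C | intermediate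
14 | methyl 4-(benzyloxy)-3-({[(1Z)-1-(4-methoxyphenyl)-3-oxo-7-(triisopropylsiloxy)hept-1-ene-4,6-diyn-1-yl]oxy}ethynyl)benzoate | COc1ccc(cc1)/C(OC#Cc1cc(C(=O)OC)ccc1OCc1ccccc1)=C/C(=O)C#CC#CO[Si](C(C)C)(C(C)C)C(C)C | intermediate
15 | methyl 4-(benzyloxy)-3-[5,6-didehydro-2-(4-methoxyphenyl)-4-oxo-7-(triisopropylsiloxy)-4H-chromen-8-yl]benzoate (benzyne, not isolated) | COc1ccc(cc1)C1=CC(=O)C2=C(O1)C(c1cc(C(=O)OC)ccc1OCc1ccccc1)=C(O[Si](C(C)C)(C(C)C)C(C)C)C#C2 | intermediate
16 | methyl 3-[5-acetoxy-2-(4-methoxyphenyl)-4-oxo-7-(triisopropylsiloxy)-4H-chromen-8-yl]-4-(benzyloxy)benzoate | COc1ccc(cc1)-c1cc(=O)c2c(OC(C)=O)cc(O[Si](C(C)C)(C(C)C)C(C)C)c(-c3cc(C(=O)OC)ccc3OCc3ccccc3)c2o1 | intermediate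
17 | methyl 4-(benzyloxy)-3-[5,7-dihydroxy-2-(4-methoxyphenyl)-4-oxo-4H-chromen-8-yl]benzoate (not isolated) | COc1ccc(cc1)-c1cc(=O)c2c(O)cc(O)c(-c3cc(C(=O)OC)ccc3OCc3ccccc3)c2o1 | intermediate
18 | methyl 4-(benzyloxy)-3-[5,7-bis(benzyloxy)-2-(4-methoxyphenyl)-4-oxo-4H-chromen-8-yl]benzoate | COc1ccc(cc1)-c1cc(=O)c2c(OCc3ccccc3)cc(OCc3ccccc3)c(-c3cc(C(=O)OC)ccc3OCc3ccccc3)c2o1 | intermediate
19 | 2',4',6'-trihydroxyacetophenone | CC(=O)c1c(O)cc(O)cc1O | starting material
20 | 1-[2,4-bis(benzyloxy)-6-hydroxyphenyl]ethan-1-one | CC(=O)c1c(O)cc(OCc2ccccc2)cc1OCc1ccccc1 | intermediate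
21 | 1-[2,4-bis(benzyloxy)-6-hydroxyphenyl]-3-{4-(benzyloxy)-3-[5,7-bis(benzyloxy)-2-(4-methoxyphenyl)-4-oxo-4H-chromen-8-yl]phenyl}propane-1,3-dione | COc1ccc(cc1)-c1cc(=O)c2c(OCc3ccccc3)cc(OCc3ccccc3)c(-c3cc(C(=O)CC(=O)c4c(O)cc(OCc5ccccc5)cc4OCc4ccccc4)ccc3OCc3ccccc3)c2o1 | intermediate
22 | 5,7-bis(benzyloxy)-8-{2-(benzyloxy)-5-[5,7-bis(benzyloxy)-4-oxo-4H-chromen-2-yl]phenyl}-2-(4-methoxyphenyl)-4H-chromen-4-one | COc1ccc(cc1)-c1cc(=O)c2c(OCc3ccccc3)cc(OCc3ccccc3)c(-c3cc(-c4cc(=O)c5c(OCc6ccccc6)cc(OCc6ccccc6)cc5o4)ccc3OCc3ccccc3)c2o1 | intermediate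
23 | podocarpusflavone A | COc1ccc(-c2cc(=O)c3c(O)cc(O)c(-c4cc(-c5cc(=O)c6c(O)cc(O)cc6o5)ccc4O)c3o2)cc1 | target

## Step count and risk assessment

Total step count: 14.
Longest linear sequence: 11 steps (3 → 23 through steps 2, 3, 4, 5, 6, 8, 9, 10, 12, 13 and 14; the line from 1 is equally long).

Least certain steps:

**Step 9 (key step, the one proposed new method).** The most likely failure is consumption of 14 before it cyclises: acid addition across its two ynol ethers, loss of the silyl group from the diynone, or oligomerisation of the electron-poor diyne. This becomes serious if the six-membered-tether cycloaddition needs a temperature at which these processes are already fast. A second failure mode is misdirected capture of the benzyne (oxygen at C6'', or silyl migration to C6''). Within the step, the first remedies would be a less acidic O–H trap and higher dilution. The fallback gives up the cycloaddition and makes the biaryl bond by known coupling chemistry, at the cost of the 6''/8'' question that the main route avoids. It sets out from 20 and returns to the route at 18. C-acylation of the doubly lithiated 20 with 4-methoxybenzoyl chloride should give 1-[2,4-bis(benzyloxy)-6-hydroxyphenyl]-3-(4-methoxyphenyl)propane-1,3-dione F1, and acid-mediated cyclodehydration should give 5,7-bis(benzyloxy)-2-(4-methoxyphenyl)-4H-chromen-4-one F2. Iodination (I2, CF3CO2Ag), which for 5-O-alkylated 5,7-dioxygenated flavones goes to C8, should give 5,7-bis(benzyloxy)-8-iodo-2-(4-methoxyphenyl)-4H-chromen-4-one F3. Suzuki–Miyaura coupling of F3 (Pd(PPh3)4, K2CO3, DMF–H2O, 90 °C) with methyl 4-(benzyloxy)-3-(4,4,5,5-tetramethyl-1,3,2-dioxaborolan-2-yl)benzoate F4 should then give 18. F4 would be made beforehand by Miyaura borylation of methyl 4-(benzyloxy)-3-bromobenzoate F5.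

**Step 6.** The most likely failure is intramolecular acylation: the ketone enolate of 7 is held next to the Weinreb carbonyl by the Z geometry and can close to a five-membered furanone before it is triflated. In addition, tert-butoxide can add to C2'' and expel the oxygen substituent in an addition–elimination. The fallback changes the geometry during this operation; it sets out from 7 and returns at 9. Irradiation of 7 (365 nm) to a photostationary mixture and chromatography should give its E isomer, methyl 4-(benzyloxy)-3-({[(1E)-3-[methoxy(methyl)amino]-1-(4-methoxyphenyl)-3-oxoprop-1-en-1-yl]oxy}acetyl)benzoate F6, in which the amide is trans to the ether oxygen and out of reach of the enolate. The conditions of step 6 should then give the E ynol ether, methyl 4-(benzyloxy)-3-({[(1E)-3-[methoxy(methyl)amino]-1-(4-methoxyphenyl)-3-oxoprop-1-en-1-yl]oxy}ethynyl)benzoate F7, and a second irradiation with separation and recycling returns 9.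

**Step 8.** The most likely failure is loss of chemoselectivity. The Weinreb amide of 9 is vinylogously deactivated, so the diynide may instead attack the benzoate, or add to C2'' and expel the alkynyloxy group, which is a good leaving group. O-to-C silyl transfer within 13 on warming is a further risk. The fallback raises the electrophilicity of C4'' instead of forcing the acyl substitution; it sets out from 9 and returns at 14. Partial reduction of the Weinreb amide (iBu2AlH, THF, −78 °C) should give methyl 4-(benzyloxy)-3-({[(1Z)-1-(4-methoxyphenyl)-3-oxoprop-1-en-1-yl]oxy}ethynyl)benzoate F8. Addition of 13 at −78 °C, where an aldehyde reacts within minutes and the ester does not, should give methyl 4-(benzyloxy)-3-({[(1Z)-3-hydroxy-1-(4-methoxyphenyl)-7-(triisopropylsiloxy)hept-1-ene-4,6-diyn-1-yl]oxy}ethynyl)benzoate F9. Oxidation of this doubly activated carbinol with MnO2 in CH2Cl2 should give 14.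

**Step 4.** The most likely failure is a sluggish addition: the ynamide is deactivated by its methoxyphenyl group and the alkoxide of 5 is hindered. Reversible alkoxide addition can also erode the Z geometry. The fallback replaces alkoxide activation of the nucleophile by π-acid activation of the alkyne: from 2 and 5, hydroalkoxylation with a monovalent gold catalyst (Ph3PAuCl/AgOTf, toluene, rt) should give 6 directly by anti addition, with oxygen delivered to the aryl-bearing carbon. No new compound is involved.

**Step 12.** The most likely failure is incomplete condensation, because the acylation is reversible and the ester is hindered by the neighbouring biaryl, together with slow opening of the unit 2 pyranone by enolate or methoxide on long exposure. The fallback builds the same diketone by intramolecular acyl transfer; it sets out from 18 and returns at 21. Saponification (LiOH, THF–H2O, rt) should give 4-(benzyloxy)-3-[5,7-bis(benzyloxy)-2-(4-methoxyphenyl)-4-oxo-4H-chromen-8-yl]benzoic acid F10. Esterification with 20 (carbodiimide, 4-(dimethylamino)pyridine) should give 2-acetyl-3,5-bis(benzyloxy)phenyl 4-(benzyloxy)-3-[5,7-bis(benzyloxy)-2-(4-methoxyphenyl)-4-oxo-4H-chromen-8-yl]benzoate F11, and Baker–Venkataraman rearrangement (KOtBu, THF) should give 21.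

## Further compounds

F1 | step 9 | 1-[2,4-bis(benzyloxy)-6-hydroxyphenyl]-3-(4-methoxyphenyl)propane-1,3-dione | COc1ccc(cc1)C(=O)CC(=O)c1c(O)cc(OCc2ccccc2)cc1OCc1ccccc1
F2 | step 9 | 5,7-bis(benzyloxy)-2-(4-methoxyphenyl)-4H-chromen-4-one | COc1ccc(cc1)-c1cc(=O)c2c(OCc3ccccc3)cc(OCc3ccccc3)cc2o1
F3 | step 9 | 5,7-bis(benzyloxy)-8-iodo-2-(4-methoxyphenyl)-4H-chromen-4-one | COc1ccc(cc1)-c1cc(=O)c2c(OCc3ccccc3)cc(OCc3ccccc3)c(I)c2o1
F4 | step 9 | methyl 4-(benzyloxy)-3-(4,4,5,5-tetramethyl-1,3,2-dioxaborolan-2-yl)benzoate | COC(=O)c1ccc(OCc2ccccc2)c(B2OC(C)(C)C(C)(C)O2)c1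
F5 | step 9 | methyl 4-(benzyloxy)-3-bromobenzoate | COC(=O)c1ccc(OCc2ccccc2)c(Br)c1
F6 | step 6 | methyl 4-(benzyloxy)-3-({[(1E)-3-[methoxy(methyl)amino]-1-(4-methoxyphenyl)-3-oxoprop-1-en-1-yl]oxy}acetyl)benzoate | COc1ccc(cc1)/C(OCC(=O)c1cc(C(=O)OC)ccc1OCc1ccccc1)=C\C(=O)N(C)OC
F7 | step 6 | methyl 4-(benzyloxy)-3-({[(1E)-3-[methoxy(methyl)amino]-1-(4-methoxyphenyl)-3-oxoprop-1-en-1-yl]oxy}ethynyl)benzoate | COc1ccc(cc1)/C(OC#Cc1cc(C(=O)OC)ccc1OCc1ccccc1)=C\C(=O)N(C)OC
F8 | step 8 | methyl 4-(benzyloxy)-3-({[(1Z)-1-(4-methoxyphenyl)-3-oxoprop-1-en-1-yl]oxy}ethynyl)benzoate | COc1ccc(cc1)/C(OC#Cc1cc(C(=O)OC)ccc1OCc1ccccc1)=C/C=O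
F9 | step 8 | methyl 4-(benzyloxy)-3-({[(1Z)-3-hydroxy-1-(4-methoxyphenyl)-7-(triisopropylsiloxy)hept-1-ene-4,6-diyn-1-yl]oxy}ethynyl)benzoate (racemic) | COc1ccc(cc1)/C(OC#Cc1cc(C(=O)OC)ccc1OCc1ccccc1)=C/C(O)C#CC#CO[Si](C(C)C)(C(C)C)C(C)C
F0 | step 4 | none | none
F10 | step 12 | 4-(benzyloxy)-3-[5,7-bis(benzyloxy)-2-(4-methoxyphenyl)-4-oxo-4H-chromen-8-yl]benzoic acid | COc1ccc(cc1)-c1cc(=O)c2c(OCc3ccccc3)cc(OCc3ccccc3)c(-c3cc(C(=O)O)ccc3OCc3ccccc3)c2o1
F11 | step 12 | 2-acetyl-3,5-bis(benzyloxy)phenyl 4-(benzyloxy)-3-[5,7-bis(benzyloxy)-2-(4-methoxyphenyl)-4-oxo-4H-chromen-8-yl]benzoate | COc1ccc(cc1)-c1cc(=O)c2c(OCc3ccccc3)cc(OCc3ccccc3)c(-c3cc(C(=O)Oc4cc(OCc5ccccc5)cc(OCc5ccccc5)c4C(C)=O)ccc3OCc3ccccc3)c2o1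
A1 | alternative 1 | 1-[2,4-bis(benzyloxy)-6-hydroxyphenyl]-3-{4-(benzyloxy)-3-[4,6-bis(benzyloxy)-2-hydroxy-3-[3-(4-methoxyphenyl)-3-oxopropanoyl]phenyl]phenyl}propane-1,3-dione | Oc1cc(OCc2ccccc2)cc(OCc2ccccc2)c1C(=O)CC(=O)c1ccc(OCc2ccccc2)c(-c2c(OCc3ccccc3)cc(OCc3ccccc3)c(C(=O)CC(=O)c3ccc(OC)cc3)c2O)c1
A2 | alternative 1 | 2-acetyl-3,5-bis(benzyloxy)phenyl 3-{3-acetyl-4,6-bis(benzyloxy)-2-[(4-methoxybenzoyl)oxy]phenyl}-4-(benzyloxy)benzoate | COc1ccc(cc1)C(=O)Oc1c(C(C)=O)c(OCc2ccccc2)cc(OCc2ccccc2)c1-c1cc(C(=O)Oc2cc(OCc3ccccc3)cc(OCc3ccccc3)c2C(C)=O)ccc1OCc1ccccc1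
A3 | alternative 2 | 2-[2-(benzyloxy)-5-bromophenyl]-5-ethoxy-3-(triisopropylsiloxy)phenol | Oc1cc(OCC)cc(O[Si](C(C)C)(C(C)C)C(C)C)c1-c1cc(Br)ccc1OCc1ccccc1
A4 | alternative 2 | 3-ethoxycyclobut-2-en-1-one | CCOC1=CC(=O)C1
A5 | alternative 2 | {[2-(benzyloxy)-5-bromophenyl]ethynyloxy}tri(propan-2-yl)silane | Brc1ccc(OCc2ccccc2)c(C#CO[Si](C(C)C)(C(C)C)C(C)C)c1
A6 | alternative 3 | methyl 3-[5,7-bis(benzyloxy)-2-(4-methoxyphenyl)-4-oxo-4H-chromen-8-yl]-4-(tert-butyldimethylsiloxy)benzoate | COC(=O)c1ccc(O[Si](C)(C)C(C)(C)C)c(-c2c(OCc3ccccc3)cc(OCc3ccccc3)c3c(=O)cc(-c4ccc(OC)cc4)oc23)c1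
A7 | alternative 3 | 5,7-bis(benzyloxy)-8-[(1E)-3-(tert-butyldimethylsiloxy)-1-(dimethylamino)buta-1,3-dien-2-yl]-2-(4-methoxyphenyl)-4H-chromen-4-one | CN(C)/C=C(\c1c(OCc2ccccc2)cc(OCc2ccccc2)c2c(=O)cc(-c3ccc(OC)cc3)oc12)C(=C)O[Si](C)(C)C(C)(C)C
A8 | alternative 3 | methyl prop-2-ynoate | C#CC(=O)OC
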